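Everything rests on one disconnection in ring B (the cyclopentane): the C–C bond joining the ring carbon that bears the isopropenyl group to its neighbour, the ring carbon that bears the CH2 bridge to ring A (the six-membered ring). Because this neighbour sits next to the tertiary carbinol carbon, retrosynthetic oxidation of the carbinol to a ketone and of the bridge carbon to an ester turns it into the acidic carbon of a β-keto ester. One asymmetric palladium-catalysed allylation then makes ring B, fixes the configuration at the isopropenyl-bearing carbon and converts a trisubstituted allylic carbonate into the isopropenyl group. The precursor is acyclic: methyl acetoacetate extended at its terminal carbon by an (E)-allylic tert-butyl carbonate.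

Key step: step 4

Remarks and assumptions on the chemistry:
- In the target the isopropenyl group is trans to the CH2 bridge and the tertiary hydroxyl is cis to it. The trans keto ester of step 4, (1R,5S), therefore maps directly onto the (1R,2S,5S)-cyclopentyl unit, provided the methyl group enters anti to the ester in step 5.
- The allylic oxygen is installed on the C5 unit before the β-keto ester exists, because SeO2-type allylic oxidation would also attack a 1,3-dicarbonyl methylene group. The leaving group is a tert-butyl carbonate, hindered enough to survive the acetoacetate dianion.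
- The sense of induction of the ligand in step 4 cannot be predicted with certainty. Both enantiomers are equally available, and a first run shows which one delivers the cyclised (1R,5S) keto ester.
- Ring A receives its two prenyl groups in two separate alkylations, each with one equivalent of prenyl bromide, so that the mono-prenyl compound can be purified before the dearomatising second alkylation.

Step 1
Reactants: 1 racemic 2-methyl-2-vinyloxirane
Product: 2 (E)-4-chloro-2-methylbut-2-en-1-ol
Conditions: TiCl4 (0.6 equiv), CH2Cl2, −85 °C; then cold 1 M HCl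
Reagents that add atoms: titanium tetrachloride, Cl[Ti](Cl)(Cl)Cl
Why: Lewis-acid-promoted conjugate (SN2') opening of a vinyl epoxide by chloride is a known route to this 1,4-chlorohydrin, in which chloride enters at the vinyl terminus as the allylic C–O bond breaks, and it should give mainly the (E) alkene that the later allyl complex requires, any (Z) isomer being removed by chromatography.

Step 2
Reactants: 2 (E)-4-chloro-2-methylbut-2-en-1-ol
Product: 3 tert-butyl (E)-4-chloro-2-methylbut-2-en-1-yl carbonate
Conditions: Boc2O (1.2 equiv), DMAP (5 mol %), CH2Cl2, 0 °C to rt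
Reagents that add atoms: di-tert-butyl dicarbonate, CC(C)(C)OC(=O)OC(=O)OC(C)(C)C
Why: DMAP-catalysed O-acylation with Boc2O (carbonate formation) should convert the primary alcohol cleanly while the allylic chloride stays intact, giving a hindered leaving group for palladium that a carbanion will not attack at its carbonyl group.

Step 3
Reactants: 4 methyl acetoacetate; 3 tert-butyl (E)-4-chloro-2-methylbut-2-en-1-yl carbonate
Product: 6 methyl (E)-8-[(tert-butoxycarbonyl)oxy]-7-methyl-3-oxooct-6-enoate, via methyl acetoacetate dianion 5 (not isolated)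
Conditions: NaH (1.1 equiv), THF, 0 °C; n-BuLi (1.05 equiv), 0 °C; then 3 (0.9 equiv), 0 °C; cold dilute HCl
Reagents that add atoms: none
Why: In this acetoacetate dianion (gamma) alkylation the terminal carbanion is by far the more nucleophilic site and should displace the primary allylic chloride by SN2 with the (E) alkene unchanged, while the tert-butyl carbonate is too hindered and too weak an acylating agent to compete at 0 °C.

Step 4
Reactants: 6 methyl (E)-8-[(tert-butoxycarbonyl)oxy]-7-methyl-3-oxooct-6-enoate
Product: 7 methyl (1R,5S)-2-oxo-5-(prop-1-en-2-yl)cyclopentane-1-carboxylate (trans)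
Conditions: Pd2(dba)3·CHCl3 (2.5 mol %), trans-N,N'-(cyclohexane-1,2-diyl)bis[2-(diphenylphosphanyl)benzamide] (7.5 mol %, the enantiomer chosen to give 7), CH2Cl2 (0.02 M), 0 °C to rt
Reagents that add atoms: none
Why: Zerovalent palladium ionises the allylic tert-butyl carbonate to a cationic 1-alkyl-2-methylallyl complex of divalent palladium, and the tert-butoxide left after loss of CO2 deprotonates the β-keto ester. The enolate carbon then attacks the alkyl-substituted allyl terminus on the face opposite the metal, forming the C1–C5 bond of 7 and leaving the rest of the allyl unit as the isopropenyl group; the closest known reaction type is the intramolecular Tsuji–Trost allylic alkylation of β-keto esters to 2-alkenylcyclopentanones, for which asymmetric versions exist. Ring B closes in the 5-exo mode, since attack at the CH2 terminus would need a seven-membered ring. The C5 stereocentre is controlled by the chiral diphosphine, which differentiates the two allyl faces that interconvert by η3–η1–η3 slippage at the unsubstituted CH2 terminus, and the C1 stereocentre, being the acidic carbon of a β-keto ester, should equilibrate to the trans arrangement. The step needs C- over O-alkylation and five- over seven-ring closure: the three-atom tether secures the ring size, any O-allylated enol ether can re-ionise under zerovalent palladium and funnel to the ketone, and high dilution suppresses intermolecular alkylation.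

Step 5
Reactants: 7 methyl (1R,5S)-2-oxo-5-(prop-1-en-2-yl)cyclopentane-1-carboxylate
Product: 8 methyl (1R,2S,5S)-2-hydroxy-2-methyl-5-(prop-1-en-2-yl)cyclopentane-1-carboxylate
Conditions: MeLi (3 equiv), dried CeCl3 (3.3 equiv), THF, −78 °C; then 7, −78 °C; aq. NH4Cl
Reagents that add atoms: methyllithium, C[Li]
Why: Organocerium 1,2-addition (MeCeCl2 from MeLi and CeCl3) relies on a weakly basic, oxophilic reagent that adds to readily enolisable ketones, 1,3-dicarbonyl compounds among them, faster than it deprotonates them, and the methyl group should enter the ketone face anti to the adjacent ester substituent, which sets the carbinol carbon as (S) with OH cis to the ester.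

Step 6
Reactants: 8 methyl (1R,2S,5S)-2-hydroxy-2-methyl-5-(prop-1-en-2-yl)cyclopentane-1-carboxylate
Product: 9 (1S,2S,3S)-2-(hydroxymethyl)-1-methyl-3-(prop-1-en-2-yl)cyclopentan-1-ol
Conditions: LiAlH4 (1.5 equiv), THF, 0 °C; aqueous work-up
Reagents that add atoms: none
Why: LiAlH4 reduction of the ester to the primary alcohol touches no stereocentre, and the low temperature should keep the intermediate β-alkoxy ester from retro-aldol cleavage.

Step 7
Reactants: 9 (1S,2S,3S)-2-(hydroxymethyl)-1-methyl-3-(prop-1-en-2-yl)cyclopentan-1-ol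
Product: 10 (1R,2S,5S)-2-hydroxy-2-methyl-5-(prop-1-en-2-yl)cyclopentane-1-carbaldehyde
Conditions: TEMPO (10 mol %), PhI(OAc)2 (1.1 equiv), CH2Cl2, rt; used at once
Reagents that add atoms: none
Why: The TEMPO/PhI(OAc)2 oxidation (oxoammonium-mediated alcohol oxidation) should stop at the aldehyde in dry CH2Cl2, cannot oxidise the tertiary alcohol and avoids the base that would epimerise or dehydrate the β-hydroxy aldehyde, which is carried on at once.

Step 8
Reactants: 11 phlorisovalerophenone [3-methyl-1-(2,4,6-trihydroxyphenyl)butan-1-one]; 12 prenyl bromide (1-bromo-3-methylbut-2-ene)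
Product: 13 3-methyl-1-[2,4,6-trihydroxy-3-(3-methylbut-2-en-1-yl)phenyl]butan-1-one (mono-prenyl phlorisovalerophenone)
Conditions: NaOMe (1.0 equiv), MeOH, 0 °C; 12 (0.8 equiv) added slowly, 0 °C to rt; 1 M HCl; chromatography
Reagents that add atoms: none
Why: Base-mediated C-prenylation of an acylphloroglucinol anion (C-alkylation of an ambident phenoxide in a protic solvent) should take place at one of the two equivalent free ring carbons, and the deficit of prenyl bromide limits over-alkylation, unreacted 11 being recovered.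

Step 9
Reactants: 13 3-methyl-1-[2,4,6-trihydroxy-3-(3-methylbut-2-en-1-yl)phenyl]butan-1-one; 12 prenyl bromide (1-bromo-3-methylbut-2-ene)
Product: 14 3,5-dihydroxy-2-(3-methylbutanoyl)-6,6-bis(3-methylbut-2-en-1-yl)cyclohexa-2,4-dien-1-one (enol form of the 6,6-diprenyl trione)
Conditions: NaOMe (2.1 equiv), MeOH, 0 °C; 12 (1.05 equiv), 0 °C to rt; 1 M HCl; chromatography
Reagents that add atoms: none
Why: In this alkylative dearomatisation of an acylphloroglucinol anion the prenyl-bearing ring carbon, the more electron-rich of the two nucleophilic carbons, should take up the second prenyl group in competition with the free carbon, and the geminal product, a non-aromatic vinylogous acid, is separated by chromatography from the aromatic 3,5-diprenyl isomer.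

Step 10
Reactants: 10 (1R,2S,5S)-2-hydroxy-2-methyl-5-(prop-1-en-2-yl)cyclopentane-1-carbaldehyde; 14 3,5-dihydroxy-2-(3-methylbutanoyl)-6,6-bis(3-methylbut-2-en-1-yl)cyclohexa-2,4-dien-1-one
Product: 16 3,5-dihydroxy-4-{[(1R,2S,5S)-2-hydroxy-2-methyl-5-(prop-1-en-2-yl)cyclopentyl]methyl}-2-(3-methylbutanoyl)-6,6-bis(3-methylbut-2-en-1-yl)cyclohexa-2,4-dien-1-one (target), via alkylidene trione 15 (not isolated)
Conditions: Hantzsch ester (diethyl 2,6-dimethyl-1,4-dihydropyridine-3,5-dicarboxylate, 1.1 equiv), L-proline (20 mol %), CH2Cl2, rt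
Reagents that add atoms: none
Why: In this three-component reductive alkylation (Knoevenagel condensation then conjugate hydride transfer from the Hantzsch ester) the only unsubstituted ring carbon of the vinylogous acid 14 condenses with aldehyde 10 to alkylidene trione 15, whose electron-poor exocyclic alkene should take up hydride faster than a second molecule of 14, so that the CH2 bridge forms without a new stereocentre and the prenyl and isopropenyl alkenes remain untouched.

Compound list
1 | racemic 2-methyl-2-vinyloxirane (isoprene monoxide) | CC1(C=C)CO1 | starting material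
2 | (E)-4-chloro-2-methylbut-2-en-1-ol | ClC/C=C(\C)CO | intermediate
3 | tert-butyl (E)-4-chloro-2-methylbut-2-en-1-yl carbonate | ClC/C=C(\C)COC(=O)OC(C)(C)C | intermediate
4 | methyl acetoacetate | CC(=O)CC(=O)OC | starting material
5 | methyl acetoacetate dianion (sodium lithium salt) | [CH2-]C(=O)[CH-]C(=O)OC.[Na+].[Li+] | intermediate (not isolated)
6 | methyl (E)-8-[(tert-butoxycarbonyl)oxy]-7-methyl-3-oxooct-6-enoate | COC(=O)CC(=O)CC/C=C(\C)COC(=O)OC(C)(C)C | intermediate
7 | methyl (1R,5S)-2-oxo-5-(prop-1-en-2-yl)cyclopentane-1-carboxylate | C=C(C)[C@H]1CCC(=O)[C@@H]1C(=O)OC | intermediate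
8 | methyl (1R,2S,5S)-2-hydroxy-2-methyl-5-(prop-1-en-2-yl)cyclopentane-1-carboxylate | C=C(C)[C@H]1CC[C@](C)(O)[C@@H]1C(=O)OC | intermediate
9 | (1S,2S,3S)-2-(hydroxymethyl)-1-methyl-3-(prop-1-en-2-yl)cyclopentan-1-ol | C=C(C)[C@H]1CC[C@](C)(O)[C@@H]1CO | intermediate
10 | (1R,2S,5S)-2-hydroxy-2-methyl-5-(prop-1-en-2-yl)cyclopentane-1-carbaldehyde | C=C(C)[C@H]1CC[C@](C)(O)[C@@H]1C=O | intermediate
11 | phlorisovalerophenone | CC(C)CC(=O)c1c(O)cc(O)cc1O | starting material
12 | prenyl bromide | CC(C)=CCBr | starting material
13 | 3-methyl-1-[2,4,6-trihydroxy-3-(3-methylbut-2-en-1-yl)phenyl]butan-1-one | CC(C)CC(=O)c1c(O)cc(O)c(CC=C(C)C)c1O | intermediate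
14 | 3,5-dihydroxy-2-(3-methylbutanoyl)-6,6-bis(3-methylbut-2-en-1-yl)cyclohexa-2,4-dien-1-one | CC(C)CC(=O)C1=C(O)C=C(O)C(CC=C(C)C)(CC=C(C)C)C1=O | intermediate
15 | 5-hydroxy-2-{[(1R,2S,5S)-2-hydroxy-2-methyl-5-(prop-1-en-2-yl)cyclopentyl]methylidene}-4-(3-methylbutanoyl)-6,6-bis(3-methylbut-2-en-1-yl)cyclohex-4-ene-1,3-dione | C=C(C)[C@H]1CC[C@](C)(O)[C@@H]1C=C1C(=O)C(CC=C(C)C)(CC=C(C)C)C(O)=C(C(=O)CC(C)C)C1=O | intermediate (not isolated)
16 | 3,5-dihydroxy-4-{[(1R,2S,5S)-2-hydroxy-2-methyl-5-(prop-1-en-2-yl)cyclopentyl]methyl}-2-(3-methylbutanoyl)-6,6-bis(3-methylbut-2-en-1-yl)cyclohexa-2,4-dien-1-one | C=C(C)[C@H]1CC[C@](C)(O)[C@@H]1CC1=C(O)C(CC=C(C)C)(CC=C(C)C)C(=O)C(C(=O)CC(C)C)=C1O | target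

Total step count: 10. Longest linear sequence: 8 (steps 1 to 7, then step 10); steps 8 and 9 form a two-step side branch that joins at step 10.

Steps most likely to fail

1. Step 4. What may go wrong is poor discrimination between the two allyl faces by the ligand, giving low enantiomeric purity, or stalling at the O-allylated enol ether. The fallback sets out from 6 and returns at 9. Ring B is closed with an achiral catalyst (Pd(PPh3)4, THF, reflux), the robust racemic form of the same cyclisation, which gives 7 together with its mirror image, methyl (1S,5R)-2-oxo-5-(prop-1-en-2-yl)cyclopentane-1-carboxylate F1. The racemate is taken through steps 5 and 6, so that 8 and 9 are accompanied by the mirror-image hydroxy ester, methyl (1S,2R,5R)-2-hydroxy-2-methyl-5-(prop-1-en-2-yl)cyclopentane-1-carboxylate F2, and the mirror-image diol, (1R,2R,3R)-2-(hydroxymethyl)-1-methyl-3-(prop-1-en-2-yl)cyclopentan-1-ol F3. The racemic diol is then resolved by lipase-catalysed acetylation of the primary hydroxyl (Pseudomonas cepacia lipase, vinyl acetate, t-BuOMe, rt). The enzyme is taken here to acetylate the mirror-image diol to [(1R,2R,5R)-2-hydroxy-2-methyl-5-(prop-1-en-2-yl)cyclopentyl]methyl acetate F4, from which unreacted 9 is separated by chromatography; a lipase of the opposite preference would be screened otherwise.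

2. Step 5. What may go wrong is deprotonation of the acidic β-keto ester instead of addition, or insufficient facial selectivity at the metal-chelated ketone. The fallback sets out from 7 and returns at 9; it takes the 1,3-dicarbonyl unit apart before the methyl group is added. NaBH4 (MeOH, 0 °C) reduces the ketone to methyl (1R,5S)-2-hydroxy-5-(prop-1-en-2-yl)cyclopentane-1-carboxylate F5 (both carbinol epimers, of no consequence). LiAlH4 (THF, 0 °C) gives (2S,3S)-2-(hydroxymethyl)-3-(prop-1-en-2-yl)cyclopentan-1-ol F6. TBSCl and imidazole (CH2Cl2, 0 °C) silylate the primary hydroxyl selectively to (2S,3S)-2-{[tert-butyl(dimethyl)silyl]oxymethyl}-3-(prop-1-en-2-yl)cyclopentan-1-ol F7. Dess–Martin periodinane (CH2Cl2, rt) gives (2S,3S)-2-{[tert-butyl(dimethyl)silyl]oxymethyl}-3-(prop-1-en-2-yl)cyclopentan-1-one F8, a ketone without a 1,3-dicarbonyl proton. MeMgBr with CeCl3 (THF, −78 °C) should add anti to the bulky, non-chelating silyloxymethyl group to give (1S,2S,3S)-2-{[tert-butyl(dimethyl)silyl]oxymethyl}-1-methyl-3-(prop-1-en-2-yl)cyclopentan-1-ol F9, and TBAF (THF, rt) returns diol 9.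

3. Step 10. What may go wrong is amine-induced dehydration, retro-aldol ring opening or epimerisation of the β-hydroxy aldehyde before the Knoevenagel condensation takes place. The fallback sets out from 8 and returns at 16. The tertiary hydroxyl is capped (TESOTf, 2,6-lutidine, CH2Cl2, −78 °C) to give methyl (1R,2S,5S)-2-methyl-5-(prop-1-en-2-yl)-2-[(triethylsilyl)oxy]cyclopentane-1-carboxylate F10. i-Bu2AlH (CH2Cl2, −78 °C) gives (1R,2S,5S)-2-methyl-5-(prop-1-en-2-yl)-2-[(triethylsilyl)oxy]cyclopentane-1-carbaldehyde F11, which cannot ring-open by retro-aldol cleavage and is far less prone to β-elimination. Reductive alkylation of 14 with this aldehyde under the conditions of step 10 passes through the silylated alkylidene trione F12 to the triethylsilyl ether of the target F13, and HF·pyridine (THF, 0 °C) returns 16.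

Further compounds
F1 | step 4 | methyl (1S,5R)-2-oxo-5-(prop-1-en-2-yl)cyclopentane-1-carboxylate | C=C(C)[C@@H]1CCC(=O)[C@H]1C(=O)OC
F2 | step 4 | methyl (1S,2R,5R)-2-hydroxy-2-methyl-5-(prop-1-en-2-yl)cyclopentane-1-carboxylate | C=C(C)[C@@H]1CC[C@@](C)(O)[C@H]1C(=O)OC
F3 | step 4 | (1R,2R,3R)-2-(hydroxymethyl)-1-methyl-3-(prop-1-en-2-yl)cyclopentan-1-ol | C=C(C)[C@@H]1CC[C@@](C)(O)[C@H]1CO
F4 | step 4 | [(1R,2R,5R)-2-hydroxy-2-methyl-5-(prop-1-en-2-yl)cyclopentyl]methyl acetate | C=C(C)[C@@H]1CC[C@@](C)(O)[C@H]1COC(C)=O
F5 | step 5 | methyl (1R,5S)-2-hydroxy-5-(prop-1-en-2-yl)cyclopentane-1-carboxylate (C-2 epimers) | C=C(C)[C@H]1CCC(O)[C@@H]1C(=O)OC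
F6 | step 5 | (2S,3S)-2-(hydroxymethyl)-3-(prop-1-en-2-yl)cyclopentan-1-ol (C-1 epimers) | C=C(C)[C@H]1CCC(O)[C@@H]1CO
F7 | step 5 | (2S,3S)-2-{[tert-butyl(dimethyl)silyl]oxymethyl}-3-(prop-1-en-2-yl)cyclopentan-1-ol (C-1 epimers) | C=C(C)[C@H]1CCC(O)[C@@H]1CO[Si](C)(C)C(C)(C)C
F8 | step 5 | (2S,3S)-2-{[tert-butyl(dimethyl)silyl]oxymethyl}-3-(prop-1-en-2-yl)cyclopentan-1-one | C=C(C)[C@H]1CCC(=O)[C@@H]1CO[Si](C)(C)C(C)(C)C
F9 | step 5 | (1S,2S,3S)-2-{[tert-butyl(dimethyl)silyl]oxymethyl}-1-methyl-3-(prop-1-en-2-yl)cyclopentan-1-ol | C=C(C)[C@H]1CC[C@](C)(O)[C@@H]1CO[Si](C)(C)C(C)(C)C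
F10 | step 10 | methyl (1R,2S,5S)-2-methyl-5-(prop-1-en-2-yl)-2-[(triethylsilyl)oxy]cyclopentane-1-carboxylate | C=C(C)[C@H]1CC[C@](C)(O[Si](CC)(CC)CC)[C@@H]1C(=O)OC
F11 | step 10 | (1R,2S,5S)-2-methyl-5-(prop-1-en-2-yl)-2-[(triethylsilyl)oxy]cyclopentane-1-carbaldehyde | C=C(C)[C@H]1CC[C@](C)(O[Si](CC)(CC)CC)[C@@H]1C=O
F12 | step 10 | 5-hydroxy-2-{[(1R,2S,5S)-2-methyl-5-(prop-1-en-2-yl)-2-[(triethylsilyl)oxy]cyclopentyl]methylidene}-4-(3-methylbutanoyl)-6,6-bis(3-methylbut-2-en-1-yl)cyclohex-4-ene-1,3-dione | C=C(C)[C@H]1CC[C@](C)(O[Si](CC)(CC)CC)[C@@H]1C=C1C(=O)C(CC=C(C)C)(CC=C(C)C)C(O)=C(C(=O)CC(C)C)C1=O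
F13 | step 10 | 3,5-dihydroxy-4-{[(1R,2S,5S)-2-methyl-5-(prop-1-en-2-yl)-2-[(triethylsilyl)oxy]cyclopentyl]methyl}-2-(3-methylbutanoyl)-6,6-bis(3-methylbut-2-en-1-yl)cyclohexa-2,4-dien-1-one | C=C(C)[C@H]1CC[C@](C)(O[Si](CC)(CC)CC)[C@@H]1CC1=C(O)C(CC=C(C)C)(CC=C(C)C)C(=O)C(C(=O)CC(C)C)=C1O
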